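Slowness came first: the initiator needs 85 s to halve, longer than the run of 40 s, so it was still feeding radicals when the run ended.

all flasks: substrate 0.15 M; gas 12 mM (held); initiator 3.8 mM; time 40 s

| run | scavenger |
|---|---|
| beta | 0.0750 M |
| epsilon | 0.0980 M |

    2 first chain carrier → ended chains A (k1 = 6.7 × 10⁷ M⁻¹ s⁻¹)
    substrate + released group ⇌ idle adduct, settled at all times (K2 = 1.8 M⁻¹)
    scavenger + released group → scavenged by-product (k3 = 27.5 M⁻¹ s⁻¹)
    reagent + first chain carrier → target + second chain carrier (k4 = 1.27 × 10⁶ M⁻¹ s⁻¹)
    gas ⇌ reagent, rate k5*(csat - [reagent]) (k5 = 6.39 s⁻¹, csat = 12 mM)
    substrate + initiating radical → capped initiator + first chain carrier (k6 = 4.78 × 10⁶ M⁻¹ s⁻¹)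
    2 second chain carrier → ended chains B (k7 = 3 × 10⁸ M⁻¹ s⁻¹)
    initiator → 2 initiating radical (k8 = 0.00816 s⁻¹)
    substrate ⇌ dormant form (K9 = 28, k9 = 0.0368 s⁻¹)
    substrate + second chain carrier → released group + first chain carrier (k10 = 2.89 × 10⁵ M⁻¹ s⁻¹)

1. part of the substrate that has reacted at the end, beta
2. part of the substrate that has reacted at the end, epsilon
3. what raising the concentration of scavenger from its lowest to its highest value here does to the part of the substrate that has reacted (changes below 5 percentage points count as none) (it rises / no change / it falls)

- percentages count the substrate that a species holds: one ended chains A counts as two
- released group is meant together with its idle adduct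
- where a step has two of a species, its rate is k times that concentration squared, and two are used at each turn
- at the start none of reagent is dissolved
- what has gone from substrate into another species counts as reacted, even if it can come back
- run time (beta): 40 s

I held [second chain carrier] at a steady state, with the radicals from the initiator ended in pairs as ended chains B. That gave 3.21 × 10⁻⁷ M. I then let the substrate leave by two doors, the chain and the dormant form, and both count as reacted. So in my reckoning it falls in a pseudo-first-order way, with a loss constant equal to the forward constant into the dormant form plus the chain constant times [second chain carrier]: 0.130 s⁻¹. I dropped the way back from the dormant form. This left 0.558% of the substrate, so my figure was 99.4% reacted in beta and in epsilon. The scavenger does not appear in the loss constant, so I expected no change.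

The forecast gave 98.9% for beta, 98.9% for epsilon and no change, its percentages lower than my figure, with this ground for the trend: “The scavenger only removes the released group, which never feeds back on the chain”.

The simulation gave 98.9% for beta and 98.9% for epsilon, so no change, the change being 0.044 percentage points. The forecast stood, and my figure was high by 0.59 points.

In beta, the fall of the substrate between 20.0 s and 40.0 s reads as a loss constant of 0.112 s⁻¹, against my 0.130 s⁻¹. With each setting moved alone, the answer for epsilon had shifted by 5 points at a time of 24.8 s, or at an initiator charge of 0.859 mM. The neighbour of epsilon charged with 9.5 × 10⁻⁴ M of initiator, a quarter of the charge in epsilon, has by the same reckoning its chain term cut to half, so the loss constant becomes 0.0833 s⁻¹ and 3.57% of the substrate should remain. That neighbour held 5.67% of the substrate charged, with 94.3% reacted.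

All constants stand for no real mixture; the flask was simulated.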